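(All runs are simulated on assumed constants, and the scatter is random.)

Enter first in the minutes that the flask is charged symmetrically, with starting material and second substrate both at 0.73 M. Noon is this flask followed to 8.00 h; winter is the earlier run with second substrate cut to 0.49 M.

in all of them: starting material 0.73 M; gas 170 mM (held); free catalyst 73 mM; impurity 16 mM

|  | second substrate | remark | time |
|---|---|---|---|
| noon | 0.73 M | the very flask that is asked about, followed so far |  |
| winter | 0.49 M | run made earlier |  |
| flask | 0.730 M |  | 40 h |

| run | time / h | target / % |
|---|---|---|
| noon | 1.50 | 0 |
| noon | 3.00 | 0.2 |
| noon | 5.00 | 1.0 |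
| noon | 6.00 | 0.7 |
| noon | 8.00 | 1.2 |
| winter | 3.00 | 0 |
| winter | 6.00 | 1.0 |
| winter | 12.0 | 2.9 |
| winter | 20.0 | 6.6 |
| winter | 40.0 | 14.2 |

(each reading ± 0.5 percentage points)

- at the start none of the gas is in solution

- south-east: doubling the amount of free catalyst, all else as stated
- south-west: doubling the transfer coefficient of the gas, all else as stated
- west: doubling the saturation concentration of gas, all else as stated

- how much target there is at 40 h, in percent of the starting material charged
- the change that raises the amount of target at 40 h, in percent of the starting material charged most ("none" if none brings more than 2 percentage points) (south-east / south-west / west / none)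
- amount of target at 40 h, in percent of the starting material charged, after south-east

The chair reported that at 6.00 h noon read 0.7% and winter 1.0%, a gap of 0.3 percentage points beside a scatter of 0.5 points, so this pair of readings does not tell the two runs apart. Winter, however, reached 14.2% at 40.0 h.

The secretary, reckoning for herself, supposed that both substrates draw on one shared turnover with neither favoured, a selectivity factor of one, and took that statistical case as the zero of the scale. This gives 0.500 for the flask and 0.598 for winter as the target share, c(starting material) over c(starting material) plus c(second substrate). The flask's share is lower than winter's, so if total turnover matches winter's, scaling winter's last reading by the two shares gives 11.9%.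

The forecaster gave 11%, range 8% to 15%, named south-east as the best change, and put the flask after it at 23%, range 14% to 32%, arguing that the slope ratio “hints that the second substrate inhibits rather than helps”. The secretary's figure for the flask is higher than the forecast's.

The flask gives 12.6% of target at 40 h. The best change is west, gaining 10 points against 7.4 points for south-east, and south-east ends at 20.0%.

    coupling partner + catalyst intermediate B → free catalyst + second product (k = 6.70 × 10⁻⁴ M⁻¹ s⁻¹)
    free catalyst + impurity → spent catalyst (k = 0.00530 M⁻¹ s⁻¹)
    gas ⇌ coupling partner, rate k3*(csat - [coupling partner]) (kL = 2.30 × 10⁻⁵ s⁻¹)
    coupling partner + catalyst intermediate A → free catalyst + target (k = 7.70 × 10⁻⁴ M⁻¹ s⁻¹)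
    second substrate + free catalyst ⇌ catalyst intermediate B (K = 0.700 M⁻¹, k = 1.50 × 10⁻⁴ M⁻¹ s⁻¹)
    starting material + free catalyst ⇌ catalyst intermediate A (K = 0.530 M⁻¹, k = 1.70 × 10⁻⁴ M⁻¹ s⁻¹)

At 40 h the flask's target amounts to 0.0919 M beside 0.0994 M of second product, so target over both products is then 0.480; the target share is 0.500 from the charges and 0.504 from the substrates standing at that time. The neighbour flask, with the same substrate charges and 0.12 M of free catalyst, holds 18.0% of target and 0.142 M of second product at 40 h, a ratio of 0.481.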